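**Strategy.** The route rests on disconnecting ring A at C5–C10 and C3–C4. Ring A shares C5–C10 with the seven-membered ring B and C4–C5 with the γ-lactone. A butenolide C4=C5, tied through C6–C7–arene (C8, C9)–C20 to a 2-silyloxydiene C10=C1–C2=C3, therefore closes rings A and B in one intramolecular Diels–Alder reaction, with the C1 oxygen already in place. The single stereocentre C6, taken from (R)-epichlorohydrin, passes its configuration to C4 and C5 and is erased later. The precursor is a hexasubstituted trimethoxyarene that carries the (R)-3-methylbutenolide on C7 and the (Z)-silyloxydiene on C20.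

Key step: step 13

Remark: atom numbers are those of the target (ring A C1–C5 and C10; ring B C5, C6, C7, C8, C9, C20, C10; quinone ring C8, C9, C11–C14; lactone carbonyl C19 on C4, lactone oxygen on C6).
Remark: the carbinol carbon of 8–10, 12–14 and 17–22 is racemic and C4 of 17–20 is unassigned; both centres disappear, so the mixtures are carried on.
Remark: C10 of 25 and 26 is written as the cis-fused epimer; the other epimer would converge in step 15.
Remark: the precursor is kept with its tert-butyldimethylsilyl and methyl groups; because the hydrogen on C6 of the butenolide is base-labile, no basic reagent is used between steps 9 and 13 except the cold enol silylation of step 12.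

**Step 1**
Reactants: 1 1,2,4-trimethoxybenzene
Product: 3 2-(2,3,6-trimethoxyphenyl)propan-2-ol, via (2,3,6-trimethoxyphenyl)lithium 2 (not isolated)
Conditions: n-BuLi, THF, 0 °C; acetone, −78 °C → rt; H2O
Reagents that add atoms: acetone CC(C)=O
Why: Directed ortho-metalation takes the ring hydrogen flanked by two methoxy groups (future C13) and the aryllithium adds to acetone; no stereocentre is formed.

**Step 2**
Reactants: 3 2-(2,3,6-trimethoxyphenyl)propan-2-ol
Product: 4 1,2,4-trimethoxy-3-(propan-2-yl)benzene
Conditions: Et3SiH, CF3CO2H, CH2Cl2, 0 °C → rt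
Reagents that add atoms: none
Why: Ionic hydrogenation, in which the tertiary benzylic alcohol ionises in acid and the cation is reduced by hydride transfer from the silane.

**Step 3**
Reactants: 4 1,2,4-trimethoxy-3-(propan-2-yl)benzene
Product: 5 1-bromo-2,4,5-trimethoxy-3-(propan-2-yl)benzene
Conditions: NBS, MeCN, 0 °C → rt
Reagents that add atoms: N-bromosuccinimide O=C1CCC(=O)N1Br
Why: Electrophilic aromatic bromination should go to the free position that is ortho to one methoxy group and para to another (future C8), since the other free position is activated by only one ortho methoxy group.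

**Step 4**
Reactants: 5 1-bromo-2,4,5-trimethoxy-3-(propan-2-yl)benzene
Product: 6 1-bromo-2-iodo-3,4,6-trimethoxy-5-(propan-2-yl)benzene
Conditions: NIS, CF3CO2H (cat.), MeCN, rt
Reagents that add atoms: N-iodosuccinimide O=C1CCC(=O)N1I
Why: Acid-activated electrophilic iodination can only take the one remaining ring hydrogen (future C9), which gives a bromide and an iodide that can be addressed one after the other.

**Step 5**
Reactants: 7 penta-1,4-dien-3-ol
Product: 8 tert-butyl(dimethyl)(penta-1,4-dien-3-yloxy)silane
Conditions: TBSCl, imidazole, DMF, rt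
Reagents that add atoms: tert-butyl(chloro)dimethylsilane CC(C)(C)[Si](C)(C)Cl
Why: Imidazole-promoted silylation of a secondary alcohol gives an ether that survives the Grignard and enolate steps.

**Step 6**
Reactants: 8 tert-butyl(dimethyl)(penta-1,4-dien-3-yloxy)silane (3 equiv), 6 1-bromo-2-iodo-3,4,6-trimethoxy-5-(propan-2-yl)benzene
Product: 10 5-(2-bromo-3,5,6-trimethoxy-4-isopropylphenyl)pent-1-en-3-yl TBS ether, via B-alkyl-9-BBN 9 (not isolated)
Conditions: 9-BBN (1.5 equiv), THF, 0 °C → rt; then 6, Pd(dppf)Cl2 (5 mol %), K3PO4 (aq), DMF, 60 °C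
Reagents that add atoms: none
Why: Anti-Markovnikov hydroboration of one vinyl group (diene in excess) is followed by B-alkyl Suzuki–Miyaura coupling, in which zerovalent palladium inserts into the C–I bond much faster than into the C–Br bond; the carbinol carbon is racemic and is oxidised later.

**Step 7**
Reactants: 10 5-(2-bromo-3,5,6-trimethoxy-4-isopropylphenyl)pent-1-en-3-yl TBS ether, 11 (R)-epichlorohydrin
Product: 14 (R)-2-(arylmethyl)oxirane carrying the C9 side chain, via arylmagnesium bromide 12 (not isolated), via chlorohydrin 13 (not isolated)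
Conditions: Mg, THF, 50 °C; CuI (10 mol %), 11, −30 → 0 °C; NaOH, MeOH–H2O, rt
Reagents that add atoms: none
Why: Copper-catalysed Grignard opening of the epoxide at its CH2 terminus (SN2) does not touch the stereocentre, and the alkoxide then displaces chloride to give the transposed terminal epoxide, whose carbinol carbon (future C6) is R.

**Step 8**
Reactants: 14 (R)-2-(arylmethyl)oxirane carrying the C9 side chain, 15 propanoic acid
Product: 18 (5S)-5-(arylmethyl)-3-methyloxolan-2-one, via dilithium propanoate dianion 16 (not isolated), via γ-hydroxy acid 17 (not isolated)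
Conditions: 15, LiN(i-Pr)2 (2 equiv per acid, acid in slight excess), THF, 0 °C; 14, 0 → 40 °C; HCl (aq); TsOH (cat.), CH2Cl2, rt
Reagents that add atoms: none
Why: The carboxylic acid dianion opens the terminal epoxide at CH2 (SN2, C6 untouched) and the γ-hydroxy acid lactonises under acid catalysis; the α-methyl centre C4 forms as a mixture that is erased in step 9.

**Step 9**
Reactants: 18 (5S)-5-(arylmethyl)-3-methyloxolan-2-one
Product: 21 (5R)-5-(arylmethyl)-3-methylfuran-2(5H)-one with the silyl ether side chain, via α-phenylselanyl lactone 19 (not isolated), via selenoxide 20 (not isolated)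
Conditions: LiN(i-Pr)2, THF, −78 °C; PhSeBr; then AcOH, H2O2 (30 %), 0 °C → rt
Reagents that add atoms: none
Why: α-Selenenylation of the lactone enolate and selenoxide syn-elimination toward the ring CH2 should give the conjugated endocyclic 3-methylbutenolide (any exocyclic methylene isomer is removed by chromatography), and C6 takes no part.

**Step 10**
Reactants: 21 (5R)-5-(arylmethyl)-3-methylfuran-2(5H)-one with the silyl ether side chain
Product: 22 (R)-butenolide with the 3-hydroxypent-4-enyl chain on C9
Conditions: HF·pyridine, THF, 0 °C → rt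
Reagents that add atoms: none
Why: Acidic fluoride desilylation is chosen over basic fluoride because the hydrogen on C6 of the butenolide is base-labile.

**Step 11**
Reactants: 22 (R)-butenolide with the 3-hydroxypent-4-enyl chain on C9
Product: 23 (R)-butenolide vinyl ketone
Conditions: Dess–Martin periodinane, CH2Cl2, 0 °C → rt
Reagents that add atoms: none
Why: Dess–Martin oxidation of the secondary allylic alcohol under neutral conditions gives the enone, which is used at once.

**Step 12**
Reactants: 23 (R)-butenolide vinyl ketone
Product: 24 (R)-butenolide (Z)-2-silyloxydiene (cycloaddition precursor)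
Conditions: TBSOTf (1.05 equiv), Et3N, CH2Cl2, −78 °C; pH 7 buffer at −78 °C
Reagents that add atoms: tert-butyldimethylsilyl trifluoromethanesulfonate CC(C)(C)[Si](C)(C)OS(=O)(=O)C(F)(F)F
Why: Soft enolisation (silyl triflate and amine) of the CH2 group C10 next to the ketone gives the thermodynamically preferred Z 2-silyloxydiene; at −78 °C and with one equivalent of triflate the more Lewis-basic ketone should be silylated faster than the butenolide, whose C6–H must stay untouched.

**Step 13**
Reactants: 24 (R)-butenolide (Z)-2-silyloxydiene (cycloaddition precursor)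
Product: 25 tetracyclic lactone with C1=C2 silyl enol ether
Conditions: PhMe (0.005 M), BHT (cat.), 180 °C, sealed tube, silylated glass
Reagents that add atoms: none
Why: This is a thermal, concerted, suprafacial [4+2] cycloaddition of normal electron demand, in which the nucleophilic diene terminus C10 bonds to the butenolide β-carbon C5 and C3 bonds to the α-carbon C4; the closest known reaction type is the intramolecular Diels–Alder reaction of 2-silyloxydienes with butenolide dienophiles. Ring A closes as the six-membered ring of the cycloaddition itself, and ring B closes as the seven-membered ring made by the tether C20–C9–C8–C7–C6 between C10 and C5, whose two arene atoms lower the entropic cost. C4 and C5 are controlled by C6: the tether leaves C6 through C7, so the diene can only reach the butenolide face that carries C7, which places C6–H, C5–H and the C4 methyl group cis on the lactone. C10 is set by the endo or exo folding (lactone carbonyl under the diene gives the cis-fused epimer written) and is irrelevant because C10 becomes sp2 in step 15. The step needs facial selectivity and para regiochemistry; the first is secured by the short tether and the second by the tether together with the polarity of the diene, while the Z enol ether geometry puts C20 on the outside of the diene so that the s-cis conformer can be reached. Heating without Lewis acid or amine should avoid Mukaiyama–Michael pathways and epimerisation at C6.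

**Step 14**
Reactants: 25 tetracyclic lactone with C1=C2 silyl enol ether
Product: 26 tetracyclic C1 ketone
Conditions: HCl (1 M), THF, 0 °C → rt
Reagents that add atoms: none
Why: Acid hydrolysis of the silyl enol ether (protonation at C2) frees the C1 ketone without base, so retro-Michael opening of ring A is avoided; C10 may epimerise but becomes sp2 in the next step.

**Step 15**
Reactants: 26 tetracyclic C1 ketone
Product: 27 dienone lactone with C6=C7 and C10=C20
Conditions: DDQ (2.2 equiv), 1,4-dioxane, 80 °C
Reagents that add atoms: none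
Why: DDQ dehydrogenation by benzylic hydride abstraction at C7 and C20 of the electron-rich arene, each followed by loss of the only neighbouring proton (C6–H, and C10–H acidified by the C1 ketone), should give the enol lactone C6=C7 and the enone C10=C20 while C4 and C5 stay untouched.

**Step 16**
Reactants: 27 dienone lactone with C6=C7 and C10=C20
Product: 28 (1R)-allylic alcohol
Conditions: NaBH4, CeCl3·7H2O, MeOH, −78 °C
Reagents that add atoms: none
Why: Luche 1,2-reduction of the enone, in which hydride should attack C1 from the face of C5–H and the C4 methyl group, anti to the cis-fused lactone bridge, so that the hydroxyl group ends on the lactone face (1R).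

**Step 17**
Reactants: 28 (1R)-allylic alcohol
Product: 29 12-O-methyl derivative of the target
Conditions: (NH4)2Ce(NO3)6 (2.5 equiv), MeCN–H2O, 0 °C
Reagents that add atoms: water O
Why: Oxidative demethylation of the para-dimethoxy pair C11/C14 by tetravalent cerium, through the arene radical cation and ipso attack of water, gives the para-quinone and leaves the C12 methoxy group as a vinylogous ester.

**Step 18**
Reactants: 29 12-O-methyl derivative of the target
Product: 30 target
Conditions: BCl3, CH2Cl2, −78 °C; H2O
Reagents that add atoms: none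
Why: Chelation-assisted cleavage of the vinylogous methyl ester, in which boron binds O12 and the neighbouring C11 carbonyl and chloride removes the methyl group by SN2 at a temperature at which the enol lactone and the allylic alcohol (as its borate) should survive.

**Compound list**
1 | 1,2,4-trimethoxybenzene | COc1ccc(OC)c(OC)c1 | starting material
2 | (2,3,6-trimethoxyphenyl)lithium | [Li]c1c(OC)c(OC)ccc1OC | intermediate
3 | 2-(2,3,6-trimethoxyphenyl)propan-2-ol | CC(C)(O)c1c(OC)c(OC)ccc1OC | intermediate
4 | 1,2,4-trimethoxy-3-(propan-2-yl)benzene | CC(C)c1c(OC)c(OC)ccc1OC | intermediate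
5 | 1-bromo-2,4,5-trimethoxy-3-(propan-2-yl)benzene (Br on future C8) | CC(C)c1c(OC)c(OC)cc(Br)c1OC | intermediate
6 | 1-bromo-2-iodo-3,4,6-trimethoxy-5-(propan-2-yl)benzene (I on future C9) | CC(C)c1c(OC)c(OC)c(I)c(Br)c1OC | intermediate
7 | penta-1,4-dien-3-ol | C=CC(O)C=C | starting material
8 | tert-butyl(dimethyl)(penta-1,4-dien-3-yloxy)silane | C=CC(O[Si](C)(C)C(C)(C)C)C=C | intermediate
9 | 9-[3-(tert-butyldimethylsilyloxy)pent-4-en-1-yl]-9-borabicyclo[3.3.1]nonane, racemic | C=CC(O[Si](C)(C)C(C)(C)C)CCB1C2CCCC1CCC2 | intermediate
10 | {[5-(2-bromo-3,5,6-trimethoxy-4-isopropylphenyl)pent-1-en-3-yl]oxy}(tert-butyl)dimethylsilane, racemic | CC(C)c1c(OC)c(OC)c(CCC(O[Si](C)(C)C(C)(C)C)C=C)c(Br)c1OC | intermediate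
11 | (R)-epichlorohydrin, (2R)-2-(chloromethyl)oxirane | ClC[C@H]1CO1 | starting material
12 | arylmagnesium bromide from 10 (Mg on C8) | CC(C)c1c(OC)c(OC)c(CCC(O[Si](C)(C)C(C)(C)C)C=C)c([Mg]Br)c1OC | intermediate
13 | (2R)-1-aryl-3-chloropropan-2-ol, aryl = 2-[3-(TBSO)pent-4-enyl]-3,4,6-trimethoxy-5-isopropylphenyl | CC(C)c1c(OC)c(OC)c(CCC(O[Si](C)(C)C(C)(C)C)C=C)c(C[C@@H](O)CCl)c1OC | intermediate
14 | (2R)-2-(arylmethyl)oxirane, same aryl group | CC(C)c1c(OC)c(OC)c(CCC(O[Si](C)(C)C(C)(C)C)C=C)c(C[C@@H]2CO2)c1OC | intermediate
15 | propanoic acid | CCC(=O)O | starting material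
16 | dilithium dianion of propanoic acid | CC=C(O[Li])O[Li] | intermediate
17 | (4S)-5-aryl-4-hydroxy-2-methylpentanoic acid, C2 epimers | CC(C)c1c(OC)c(OC)c(CCC(O[Si](C)(C)C(C)(C)C)C=C)c(C[C@@H](O)CC(C)C(=O)O)c1OC | intermediate
18 | (5S)-5-(arylmethyl)-3-methyloxolan-2-one, C3 epimers | CC(C)c1c(OC)c(OC)c(CCC(O[Si](C)(C)C(C)(C)C)C=C)c(C[C@H]2OC(=O)C(C)C2)c1OC | intermediate
19 | (5R)-5-(arylmethyl)-3-methyl-3-(phenylselanyl)oxolan-2-one, C3 epimers | CC(C)c1c(OC)c(OC)c(CCC(O[Si](C)(C)C(C)(C)C)C=C)c(C[C@H]2OC(=O)C(C)([Se]c3ccccc3)C2)c1OC | intermediate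
20 | selenoxide of 19 | CC(C)c1c(OC)c(OC)c(CCC(O[Si](C)(C)C(C)(C)C)C=C)c(C[C@H]2OC(=O)C(C)([Se](=O)c3ccccc3)C2)c1OC | intermediate
21 | (5R)-5-(arylmethyl)-3-methylfuran-2(5H)-one, side chain as TBS ether | CC(C)c1c(OC)c(OC)c(CCC(O[Si](C)(C)C(C)(C)C)C=C)c(C[C@H]2OC(=O)C(C)=C2)c1OC | intermediate
22 | (5R)-5-{[2-(3-hydroxypent-4-enyl)-3,4,6-trimethoxy-5-isopropylphenyl]methyl}-3-methylfuran-2(5H)-one | CC(C)c1c(OC)c(OC)c(CCC(O)C=C)c(C[C@H]2OC(=O)C(C)=C2)c1OC | intermediate
23 | (5R)-5-{[2-(3-oxopent-4-enyl)-3,4,6-trimethoxy-5-isopropylphenyl]methyl}-3-methylfuran-2(5H)-one | CC(C)c1c(OC)c(OC)c(CCC(=O)C=C)c(C[C@H]2OC(=O)C(C)=C2)c1OC | intermediate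
24 | (5R)-5-{[2-((2Z)-3-(tert-butyldimethylsilyloxy)penta-2,4-dienyl)-3,4,6-trimethoxy-5-isopropylphenyl]methyl}-3-methylfuran-2(5H)-one | CC(C)c1c(OC)c(OC)c(C/C=C(\O[Si](C)(C)C(C)(C)C)C=C)c(C[C@H]2OC(=O)C(C)=C2)c1OC | intermediate
25 | (4S,5R,6R,10S) tetracyclic 19,6-lactone, 11,12,14-trimethoxyarene, C1=C2 TBS enol ether; H on C5, C6, C10 and the C4 methyl group all cis | CC(C)c1c(OC)c(OC)c2c(C[C@H]3OC(=O)[C@@]4(C)CC=C(O[Si](C)(C)C(C)(C)C)[C@@H](C2)[C@@H]34)c1OC | intermediate
26 | (4S,5R,6R,10S) tetracyclic 19,6-lactone with C1 ketone | CC(C)c1c(OC)c(OC)c2c(C[C@H]3OC(=O)[C@@]4(C)CCC(=O)[C@@H](C2)[C@@H]34)c1OC | intermediate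
27 | (4S,5R) 1-oxo-6,10(20)-diene 19,6-lactone, trimethoxyarene | CC(C)c1c(OC)c(OC)c2c(C=C3OC(=O)[C@@]4(C)CCC(=O)C(=C2)[C@@H]34)c1OC | intermediate
28 | (1R,4S,5R) 1-hydroxy-6,10(20)-diene 19,6-lactone, trimethoxyarene | CC(C)c1c(OC)c(OC)c2c(C=C3OC(=O)[C@@]4(C)CC[C@@H](O)C(=C2)[C@@H]34)c1OC | intermediate
29 | (1R,4S,5R) 12-O-methyl derivative of the target | CC(C)C1=C(OC)C(=O)C2=C(C=C3OC(=O)[C@@]4(C)CC[C@@H](O)C(=C2)[C@@H]34)C1=O | intermediate
30 | (1R,4S,5R) target | CC(C)C1=C(O)C(=O)C2=C(C=C3OC(=O)[C@@]4(C)CC[C@@H](O)C(=C2)[C@@H]34)C1=O | target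

**Totals.** 18 steps in all; the longest linear sequence is 17 steps (steps 1–4 and 6–18; step 5 prepares the coupling partner).

**Steps most likely to fail**

Step 13. The cycloaddition may not outrun decomposition: the trisubstituted, α-methylated dienophile and the seven-membered tether ring raise the barrier, and long heating invites desilylation or polymerisation of the diene. The fallback forms the same two bonds one after the other by polar chemistry. Starting from 24, TiCl4 in CH2Cl2 at −78 °C should trigger an intramolecular Mukaiyama–Michael addition of C10 to C5 (7-exo-trig, on the C7 face for the same tether reason). Aqueous work-up would give the ring B keto lactone with a free vinyl ketone F1. Catalytic KOt-Bu in THF/t-BuOH at 0 °C should then let the lactone enolate at C4 add to the enone terminus C3 (6-endo-trig). Only the cis-fused lactone can form, so C4 follows C5, and the route is rejoined at ketone 26.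

Step 12. Configuration at C6 may be lost: if the silyl triflate also activates the butenolide, the amine removes the C6 proton, a 2-silyloxyfuran forms and the only source of asymmetry is racemised. The fallback keeps the dienophile latent while base is present. It starts from selenide 19, isolated after the selenenylation of step 9 without adding peroxide. HF·pyridine would give the selenide allylic alcohol F2. Parikh–Doering oxidation (SO3·pyridine, DMSO, i-Pr2NEt), which leaves selenium alone, would give the selenide vinyl ketone F3. TBSOTf and Et3N would give the selenide silyloxydiene F4, whose lactone has no acidic hydrogen. Only then would NaIO4 with NaHCO3 in aqueous THF at 0 °C oxidise selenium; the selenoxide F5 should eliminate at room temperature, and the route is rejoined at precursor 24.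

Step 15. Reactivity may be uneven and oxidation may go too far: C20 may lag behind C7, and once both alkenes are present excess DDQ can abstract hydride from the doubly allylic C5–H of the benzocycloheptatriene, which would destroy C5. The fallback separates the two dehydrogenations and gives C10=C20 to enolate chemistry. Starting from 26, TMSCl, NaI and Et3N in MeCN should give the more substituted trimethylsilyl enol ether F6 (C1=C10). Saegusa–Ito oxidation with Pd(OAc)2 (divalent palladium) in MeCN should give the C10=C20 enone F7 by β-hydride loss from benzylic C20. One equivalent of DDQ then has only C7 left to attack, and the route is rejoined at dienone 27.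

**Further compounds**
F1 | step 13 | ring B keto lactone with C5–C10 bond, saturated lactone (C4–H) and vinyl ketone at C1; C5 and C6 as in 25 | CC(C)c1c(OC)c(OC)c2c(C[C@H]3OC(=O)C(C)[C@H]3C(C2)C(=O)C=C)c1OC
F2 | step 12 | (5R)-3-methyl-3-(phenylselanyl)oxolan-2-one with the 3-hydroxypent-4-enyl chain on C9 | CC(C)c1c(OC)c(OC)c(CCC(O)C=C)c(C[C@H]2OC(=O)C(C)([Se]c3ccccc3)C2)c1OC
F3 | step 12 | (5R)-3-methyl-3-(phenylselanyl)oxolan-2-one with the 3-oxopent-4-enyl chain on C9 | CC(C)c1c(OC)c(OC)c(CCC(=O)C=C)c(C[C@H]2OC(=O)C(C)([Se]c3ccccc3)C2)c1OC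
F4 | step 12 | (5R)-3-methyl-3-(phenylselanyl)oxolan-2-one with the (Z)-3-(TBSO)penta-2,4-dienyl chain on C9 | CC(C)c1c(OC)c(OC)c(C/C=C(\O[Si](C)(C)C(C)(C)C)C=C)c(C[C@H]2OC(=O)C(C)([Se]c3ccccc3)C2)c1OC
F5 | step 12 | selenoxide of F4 | CC(C)c1c(OC)c(OC)c(C/C=C(\O[Si](C)(C)C(C)(C)C)C=C)c(C[C@H]2OC(=O)C(C)([Se](=O)c3ccccc3)C2)c1OC
F6 | step 15 | trimethylsilyl enol ether C1=C10 of ketone 26 | CC(C)c1c(OC)c(OC)c2c(C[C@H]3OC(=O)[C@@]4(C)CCC(O[Si](C)(C)C)=C(C2)[C@@H]34)c1OC
F7 | step 15 | (4S,5R,6R) 1-oxo-10(20)-ene 19,6-lactone with saturated C6–C7 | CC(C)c1c(OC)c(OC)c2c(C[C@H]3OC(=O)[C@@]4(C)CCC(=O)C(=C2)[C@@H]34)c1OC
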